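The amber flask is to be run on to 10 d; the green run, charged at 30 mM against the amber 20 mM, was followed to 8.00 d. Both carry the same loading of initiator.

| flask | starting material | coupling partner | initiator | remark | time |
|---|---|---|---|---|---|
| amber | 20 mM | 1.05 equiv | 5 mol% | the very flask that is asked about, followed so far |  |
| green | 30 mM | 1.05 equiv | 5 mol% | run made earlier |  |
| flask | 20 mM | 1.05 equiv | 5 mol% |  | 10 d |

amber run (percent of the starting material charged)

| time / h | starting material / % | product / % |
|---|---|---|
| 10.0 | 78.5 | 21.6 |
| 20.0 | 69.5 | 29.8 |
| 30.0 | 65.9 | 30.7 |
| 40.0 | 66.1 | 34.3 |
| 50.0 | 64.2 | 34.9 |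

green run (percent of the starting material charged)

| time / d | starting material / % | product / % |
|---|---|---|
| 0.625 | 67.9 | 31.6 |
| 1.04 | 64.9 | 34.1 |
| 2.08 | 62.4 | 39.1 |
| 4.00 | 60.0 | 39.4 |
| 8.00 | 56.6 | 37.9 |

(scatter of a reading: 1 percentage point)

- part of the starting material that has reacted at 10 d
- share of the unused coupling partner that is free and not bound as idle adduct, at 10 d

- the analysis behind the earlier runs scatters by 1 percentage point, standard deviation
- the earlier runs do not show how much of coupling partner is bound; that part of a forecast is a guess

On the first rung of the ladder, amber product appears at 0.518 d⁻¹ of the charge over the first 10.0 h. On the next rung that burst is over: amber product reads 34.3% and then 34.9%, so this reckoning freezes it at their mean, 34.6%.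

The last rung shows in the green run, where product reads level within its scatter from 2.08 d on while starting material goes from 62.4% to 56.6%. At 8.00 d, 5.50% of the charge is in neither species. That gives 0.00687 d⁻¹, the leak: the share of the charge per day that leaves starting material without becoming product. It is far slower than the burst, and it rests on readings scattering by 1 percentage point.

This reckoning carries the green leak over to the amber flask unchanged, as a guess, since the two differ in charge; over 10 d it amounts to 6.87%. Added to the frozen product, this gives 41.5% reacted in the amber flask.

The forecast, from the drift of starting material instead, says 42% reacted after “adding about 190 h of that drift”, and guesses 75% free for the coupling partner.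

The flask gives 39.1% reacted and 90.6% free.

    initiator → 2 initiating radical (k = 0.00260 h⁻¹)
    starting material + initiating radical → capped initiator + first chain carrier (k = 1.40 × 10⁵ M⁻¹ s⁻¹)
    coupling partner + first chain carrier ⇌ product + second chain carrier (K = 5.00, k = 11000 M⁻¹ s⁻¹)
    starting material + second chain carrier → released group + first chain carrier (k = 18000 M⁻¹ s⁻¹)
    2 first chain carrier → ended chains (k = 1.00 × 10⁹ M⁻¹ s⁻¹)
    coupling partner + released group ⇌ idle adduct, settled at all times (K = 15.0 M⁻¹)
    coupling partner → decomposed reagent (k = 0.0660 h⁻¹)

At 10.0 d the amber flask holds 34.5% product and 4.64% ended chains, a percentage in which each ended chain counts as two, against the leak's 6.87%, a ratio of 1.48. The neighbouring flask with 20 mol% of initiator reaches 70.0% reacted with 51.4% product. The leak scaled to that loading reckons 27.5% over 10 d, and that neighbouring flask holds 18.6% ended chains, a ratio of 1.48.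

(All runs are calculated on assumed constants, and the scatter is random.)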